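The last reading of Friday's flask at 70 °C shows a lower excess than the last reading of Saturday's flask at 42 °C, although it was taken earlier. The single-handed catalyst makes left-handed product in excess, and the turning of left-handed product into right-handed product (racemisation) can erase that excess while the flask stands.

| setting | Wednesday's | Friday's | Saturday's | winter | noon | spring | dusk |
|---|---|---|---|---|---|---|---|
| left-handed substrate | 0.034 M | 0.075 M | 0.050 M | 0.050 M | 0.050 M | 0.050 M | 0.050 M |
| right-handed substrate | 0.034 M | 0.075 M | 0.050 M | 0.050 M | 0.050 M | 0.050 M | 0.050 M |
| coupling partner | 2 equiv | 2 equiv | 2 equiv | 2.00 equiv | 2.00 equiv | 2.00 equiv | 2.00 equiv |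
| catalyst | 5 mol% | 5 mol% | 10 mol% | 5 mol% | 5 mol% | 5 mol% | 5 mol% |
| temperature | 42 °C | 70 °C | 42 °C | 30 °C |  | 55 °C | 80 °C |
| remark | run made earlier | run made earlier | run made earlier |  | at 80 °C until 1.5 min, from then on at 30 °C |  |  |
| time |  |  |  | 3.0 min | 3.0 min | 3.0 min | 3.0 min |

| run | time / s | left-handed product / % | right-handed product / % |
|---|---|---|---|
| Wednesday's | 15.0 | 1.2 | 0.4 |
| Wednesday's | 40.0 | 5.6 | 2.3 |
| Wednesday's | 80.0 | 8.2 | 0.6 |
| Wednesday's | 120 | 12.5 | 1.5 |
| Friday's | 10.0 | 14.5 | 1.7 |
| Friday's | 15.0 | 17.2 | 4.1 |
| Friday's | 20.0 | 18.0 | 6.6 |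
| Friday's | 30.0 | 17.5 | 10.0 |
| Saturday's | 10.0 | 5.9 | 1.4 |
| Saturday's | 20.0 | 8.8 | 0.5 |
| Saturday's | 50.0 | 19.5 | 2.6 |
| Saturday's | 120 | 30.4 | 4.0 |

(standard deviation of a reading: 1 percentage point)

- the flask with the highest excess of left-handed product over right-handed product ("all alike" if they lie within 1.5 percentage points) (winter / noon / spring / dusk / all alike)
- excess of left-handed product over right-handed product at the end, winter
- excess of left-handed product over right-handed product at the end, noon
- excess of left-handed product over right-handed product at the end, spring
- excess of left-handed product over right-handed product at the end, dusk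

The question turned round: for a hot flask to lead, its excess would have to survive the whole run. The test is the erosion rate, the powers of ten of excess lost per unit time. It is a net reading, because the two products together read higher at the end of Friday's flask than at its start, and it carries the scatter. Friday's flask reads an excess of 79.0 % at 10.0 s and 27.3 % at 30.0 s, so:

erosion rate = decimal logarithm of (first excess / last excess) / time between = 1.39 /min

powers of ten lost in 3.0 min = 4.17

A hot flask would need this figure near zero. Carried unchanged to dusk, though dusk stands hotter at 80 °C, it is 4.17, so this reckoning puts dusk near zero excess. Saturday's flask reads 76.5 % at 50.0 s and 76.7 % at 120 s, but with 1 percentage point of scatter on each reading this pair does not tell whether erosion runs there; both readings stand above Friday's last excess. This reckoning therefore expects winter, colder still, to stand nearer Saturday's readings than Friday's last one, and to lead.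

The forecast names winter, with 80 % for winter, −1.5 % for noon, 28 % for spring and 0 % for dusk, and says of noon that “cooling cannot recover it”.

Winter leads at 93.1 %, with noon at 5.17 %, spring at 25.0 % and dusk at 0.435 %. In dusk the relaxation half-life of the two products by racemisation alone is 0.0609 min, short against the 3.0 min run. On noon's hot stretch of 1.5 min the erosion rate gives 2.08 powers of ten. Noon held 20.4 % left-handed and 19.6 % right-handed product at 1.50 min, then reached 21.8 % and 19.6 % by 3.00 min.

    coupling partner + catalyst + left-handed substrate → catalyst + left-handed product (k = 115 /M²/s, Ea = 38.0 kJ/mol)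
    coupling partner + catalyst + right-handed substrate → catalyst + right-handed product (k = 0.813 /M²/s, Ea = 50.0 kJ/mol)
    coupling partner ⇌ dormant form (K = 0.240, k = 0.0258 /s, Ea = 105 kJ/mol, ΔH = −24.0 kJ/mol)
    left-handed product ⇌ right-handed product (k = 0.0949 /s, Ea = 102 kJ/mol)
    (constants at 80 °C)

Dusk read at 50 s: counted 40.0 s from Friday's first excess, the erosion rate leaves 9.35 %. The computed excess of that neighbour is 5.62 %.

(The earlier runs and the new flask are simulated on assumed constants.)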